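**Plan**

1. Retrosynthesis first removes the protecting groups (O5–CH3, O6–CH3, O2'–benzyl), then opens ring C at O1–C2 to give an o-hydroxyaryl ynone.
2. The ynone is cut at O1–C8a and C4–C4a together: ring A becomes 3,4,5,6-tetramethoxybenzyne, and the rest (O1, C4, C3, C2, ring B) becomes a 3-arylpropiolic acid.
3. Enabling feature: O1 on C8a and the C4 carbonyl on C4a are ortho neighbours on ring A, and C5, C6, C7 and C8 all carry oxygen, so the two aryne carbons are equivalent and no regiochemical question arises.
4. Forward: ring A is carried complete from 1,2,3,4-tetramethoxybenzene (steps 1–3) and ring B with its three-carbon chain from 2-hydroxy-6-methoxybenzaldehyde (steps 4–6). They are joined in step 7, ring C closes in step 8 (6-endo), and steps 9–10 unmask O2', O5 and O6.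
5. The target has no stereocenter. The selectivities to secure are C- versus O-acylation (step 7), 6-endo versus 5-exo closure (step 8) and the chelation-directed choice of O5 and O6 (step 10).

Key step: step 7

Numbering: flavone numbering is used throughout (O1, C2–C4, C4a, C5–C8, C8a; ring B primed).

**Route**

Step 1
Reactants: 1 1,2,3,4-tetramethoxybenzene
Product: 4 2,3,4,5-tetramethoxyphenol, via 2,3,4,5-tetramethoxyphenyllithium 2 (not isolated), via dimethyl (2,3,4,5-tetramethoxyphenyl)boronate 3 (not isolated)
Conditions: n-BuLi, TMEDA, THF, 0 °C; B(OMe)3, −78 °C to rt; AcOH, 30% H2O2, 0 °C to rt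
Reagents that add atoms: hydrogen peroxide, OO (the phenol oxygen of 4); in the intermediates only: n-butyllithium, [Li]CCCC (lithium of 2) and trimethyl borate, COB(OC)OC (boron and methoxy groups of 3)
Why: Directed ortho-lithiation (the two ring C–H bonds are equivalent and each lies next to a methoxy group) followed by borylation and peroxide oxidation of the arylboronate (lithiation–borylation–oxidation) should give the phenol without touching the methyl ethers.

Step 2
Reactants: 4 2,3,4,5-tetramethoxyphenol
Product: 5 2-bromo-3,4,5,6-tetramethoxyphenol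
Conditions: NBS (1.0 equiv), CH2Cl2, −20 to 0 °C, dark, anhydrous
Reagents that add atoms: N-bromosuccinimide, O=C1CCC(=O)N1Br
Why: Electrophilic aromatic bromination can only occur at the single remaining ring C–H, which is ortho to the free hydroxyl, and low temperature with exclusion of water should hold back oxidation of the para-methoxyphenol to a quinone.

Step 3
Reactants: 5 2-bromo-3,4,5,6-tetramethoxyphenol
Product: 8 2,3,4,5-tetramethoxy-6-(trimethylsilyl)phenyl trifluoromethanesulfonate, via (2-bromo-3,4,5,6-tetramethoxyphenoxy)trimethylsilane 6 (not isolated), via lithium 2,3,4,5-tetramethoxy-6-(trimethylsilyl)phenolate 7 (not isolated)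
Conditions: HMDS, THF, 65 °C, then volatiles removed; n-BuLi, THF, −78 °C; Tf2O, −78 °C to rt
Reagents that add atoms: hexamethyldisilazane, C[Si](C)(C)N[Si](C)(C)C; trifluoromethanesulfonic anhydride, O=S(=O)(OS(=O)(=O)C(F)(F)F)C(F)(F)F; in intermediate 7 only: n-butyllithium, [Li]CCCC
Why: O-silylation, bromine–lithium exchange and the 1,3 oxygen-to-carbon silyl shift of the aryllithium (retro-Brook rearrangement) place silicon on the carbon that carried bromine, and the lithium phenoxide is then trapped as the triflate, the usual one-flask entry to o-silylaryl triflate aryne precursors.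

Step 4
Reactants: 9 2-hydroxy-6-methoxybenzaldehyde
Product: 10 2-(benzyloxy)-6-methoxybenzaldehyde
Conditions: BnBr, K2CO3, DMF, 60 °C
Reagents that add atoms: benzyl bromide, BrCc1ccccc1
Why: Williamson ether synthesis on the only phenol; benzyl is chosen because it should survive butyllithium at −78 °C, fluoride and amines and leaves later by hydrogenolysis.

Step 5
Reactants: 10 2-(benzyloxy)-6-methoxybenzaldehyde
Product: 11 1-(benzyloxy)-2-(2,2-dibromoethenyl)-3-methoxybenzene
Conditions: CBr4, PPh3, CH2Cl2, 0 °C
Reagents that add atoms: carbon tetrabromide, BrC(Br)(Br)Br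
Why: First stage of the Corey–Fuchs homologation, a Wittig olefination by the dibromomethylene ylide generated in the flask from CBr4 and PPh3.

Step 6
Reactants: 11 1-(benzyloxy)-2-(2,2-dibromoethenyl)-3-methoxybenzene
Product: 13 3-[2-(benzyloxy)-6-methoxyphenyl]prop-2-ynoic acid, via lithium arylacetylide 12 (not isolated)
Conditions: n-BuLi (2.2 equiv), THF, −78 °C; CO2 (gas), −78 °C to rt; aq HCl
Reagents that add atoms: carbon dioxide, O=C=O; in intermediate 12 only: n-butyllithium, [Li]CCCC
Why: Second stage of the Corey–Fuchs sequence (bromine–lithium exchange, Fritsch–Buttenberg–Wiechell 1,2-shift, deprotonation) gives the lithium acetylide, which is carboxylated by CO2, and at −78 °C the benzyl ether should not be metalated.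

Step 7
Reactants: 8 2,3,4,5-tetramethoxy-6-(trimethylsilyl)phenyl trifluoromethanesulfonate; 13 3-[2-(benzyloxy)-6-methoxyphenyl]prop-2-ynoic acid
Product: 16 3-[2-(benzyloxy)-6-methoxyphenyl]-1-(2-hydroxy-3,4,5,6-tetramethoxyphenyl)prop-2-yn-1-one, via 3,4,5,6-tetramethoxybenzyne 14 (not isolated), via ortho-cesiated aryl propiolate 15 (not isolated)
Conditions: 8 (1.5 equiv), CsF (4 equiv), THF, 125 °C, sealed tube; aq NH4Cl quench as soon as 13 is consumed
Reagents that add atoms: cesium fluoride, [Cs+].[F-] (cesium of intermediate 15 only; every atom of 16 comes from 8 and 13)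
Why: Fluoride removes the silyl group of 8 and triflate departs to give the symmetric aryne 14; the cesium carboxylate of 13 adds through oxygen, and the aryl anion 15 attacks its own ester carbonyl through a four-membered transition state whose collapse moves the acyl group from oxygen to the neighbouring carbon, so that O1–C8a and C4–C4a are both in place after one operation. The closest known reaction type is the intermolecular insertion of arynes into the C–O bond of carboxylic acids, which is established for benzoic, cinnamic and arylpropiolic acids. No ring is closed and no stereocenter is created in this step. Regiochemistry needs no control because both carbons of the triple bond of 14 are flanked by methoxy groups and are equivalent, so either sense of addition leads to the same ynone with all four remaining ring-A oxygens in place. The selectivity that is needed is C-acylation over simple O-arylation, and the aprotic medium and high temperature are chosen so that the intramolecular acyl shift outruns protonation of 15. The product is expected to persist as the carbonyl-chelated phenol, whose closure onto the alkyne is slowed by the electron-rich, di-ortho-oxygenated aryl group at the alkyne terminus.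

Step 8
Reactants: 16 3-[2-(benzyloxy)-6-methoxyphenyl]-1-(2-hydroxy-3,4,5,6-tetramethoxyphenyl)prop-2-yn-1-one
Product: 18 2-[2-(benzyloxy)-6-methoxyphenyl]-5,6,7,8-tetramethoxy-4H-chromen-4-one, via diethylamino enone 17 (not isolated)
Conditions: Et2NH (5 equiv), EtOH, reflux
Reagents that add atoms: diethylamine, CCNCC (held only in intermediate 17 and released again; nothing is added to 18)
Why: Amine-mediated ring closure: conjugate addition of diethylamine gives enaminone 17, and intramolecular addition–elimination by the phenol oxygen at the amine-bearing carbon can only form the six-membered ring (6-endo, flavone and not aurone), releasing the amine.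

Step 9
Reactants: 18 2-[2-(benzyloxy)-6-methoxyphenyl]-5,6,7,8-tetramethoxy-4H-chromen-4-one
Product: 19 2-(2-hydroxy-6-methoxyphenyl)-5,6,7,8-tetramethoxy-4H-chromen-4-one
Conditions: H2 (1 atm), 10% Pd/C, EtOAc–MeOH, rt
Reagents that add atoms: none
Why: Catalytic hydrogenolysis of the aryl benzyl ether under mild conditions, which should leave the pyranone double bond and the methyl ethers untouched; removing benzyl here keeps benzyl cations out of the Lewis-acid step.

Step 10
Reactants: 19 2-(2-hydroxy-6-methoxyphenyl)-5,6,7,8-tetramethoxy-4H-chromen-4-one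
Product: 21 5,6-dihydroxy-2-(2-hydroxy-6-methoxyphenyl)-7,8-dimethoxy-4H-chromen-4-one (the target), via 5-hydroxy-6,7,8-trimethoxy flavone 20 (not isolated)
Conditions: AlBr3 (excess), MeCN, 0 °C to rt; then dilute aq HCl, 60 °C, short
Reagents that add atoms: none
Why: Chelation-controlled Lewis-acid demethylation: aluminium held between the C4 carbonyl and O5 directs bromide to the 5-methyl group, the resulting 5-O-aluminium phenoxide then chelates O6 in a five-membered ring so that the 6-methyl group follows, while the methoxy groups at C7, C8 and C6' have no aluminium-bearing neighbour and should stay, and the mild acetonitrile medium is chosen to avoid acid-induced opening and reclosure of the pyranone (Wessely–Moser isomerisation).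

**Compound list**

1 | 1,2,3,4-tetramethoxybenzene | COc1ccc(OC)c(OC)c1OC | starting material
2 | 2,3,4,5-tetramethoxyphenyllithium | [Li]c1cc(OC)c(OC)c(OC)c1OC | intermediate
3 | dimethyl (2,3,4,5-tetramethoxyphenyl)boronate | COB(OC)c1cc(OC)c(OC)c(OC)c1OC | intermediate
4 | 2,3,4,5-tetramethoxyphenol | COc1cc(O)c(OC)c(OC)c1OC | intermediate
5 | 2-bromo-3,4,5,6-tetramethoxyphenol | COc1c(O)c(Br)c(OC)c(OC)c1OC | intermediate
6 | (2-bromo-3,4,5,6-tetramethoxyphenoxy)trimethylsilane | COc1c(O[Si](C)(C)C)c(Br)c(OC)c(OC)c1OC | intermediate
7 | lithium 2,3,4,5-tetramethoxy-6-(trimethylsilyl)phenolate | [Li+].[O-]c1c([Si](C)(C)C)c(OC)c(OC)c(OC)c1OC | intermediate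
8 | 2,3,4,5-tetramethoxy-6-(trimethylsilyl)phenyl trifluoromethanesulfonate | COc1c(OC)c(OC)c([Si](C)(C)C)c(OS(=O)(=O)C(F)(F)F)c1OC | intermediate
9 | 2-hydroxy-6-methoxybenzaldehyde | COc1cccc(O)c1C=O | starting material
10 | 2-(benzyloxy)-6-methoxybenzaldehyde | COc1cccc(OCc2ccccc2)c1C=O | intermediate
11 | 1-(benzyloxy)-2-(2,2-dibromoethenyl)-3-methoxybenzene | COc1cccc(OCc2ccccc2)c1C=C(Br)Br | intermediate
12 | {[2-(benzyloxy)-6-methoxyphenyl]ethynyl}lithium | [Li]C#Cc1c(OC)cccc1OCc1ccccc1 | intermediate
13 | 3-[2-(benzyloxy)-6-methoxyphenyl]prop-2-ynoic acid | COc1cccc(OCc2ccccc2)c1C#CC(=O)O | intermediate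
14 | 3,4,5,6-tetramethoxybenzyne (1,2-didehydro-3,4,5,6-tetramethoxybenzene) | COC1=C(OC)C(OC)=C(OC)C#C1 | intermediate
15 | [2-({3-[2-(benzyloxy)-6-methoxyphenyl]prop-2-ynoyl}oxy)-3,4,5,6-tetramethoxyphenyl]cesium | [Cs]c1c(OC)c(OC)c(OC)c(OC)c1OC(=O)C#Cc1c(OC)cccc1OCc1ccccc1 | intermediate
16 | 3-[2-(benzyloxy)-6-methoxyphenyl]-1-(2-hydroxy-3,4,5,6-tetramethoxyphenyl)prop-2-yn-1-one | COc1cccc(OCc2ccccc2)c1C#CC(=O)c1c(O)c(OC)c(OC)c(OC)c1OC | intermediate
17 | 3-[2-(benzyloxy)-6-methoxyphenyl]-3-(diethylamino)-1-(2-hydroxy-3,4,5,6-tetramethoxyphenyl)prop-2-en-1-one (push–pull double bond, E and Z forms interconvert, drawn without descriptor) | CCN(CC)C(=CC(=O)c1c(O)c(OC)c(OC)c(OC)c1OC)c1c(OC)cccc1OCc1ccccc1 | intermediate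
18 | 2-[2-(benzyloxy)-6-methoxyphenyl]-5,6,7,8-tetramethoxy-4H-chromen-4-one | COc1cccc(OCc2ccccc2)c1-c1cc(=O)c2c(OC)c(OC)c(OC)c(OC)c2o1 | intermediate
19 | 2-(2-hydroxy-6-methoxyphenyl)-5,6,7,8-tetramethoxy-4H-chromen-4-one | COc1cccc(O)c1-c1cc(=O)c2c(OC)c(OC)c(OC)c(OC)c2o1 | intermediate
20 | 5-hydroxy-2-(2-hydroxy-6-methoxyphenyl)-6,7,8-trimethoxy-4H-chromen-4-one (present as its aluminium chelate) | COc1cccc(O)c1-c1cc(=O)c2c(O)c(OC)c(OC)c(OC)c2o1 | intermediate
21 | 5,6,2'-trihydroxy-7,8,6'-trimethoxyflavone | COc1cccc(O)c1-c1cc(=O)c2c(O)c(O)c(OC)c(OC)c2o1 | target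

**Step count and risks**

Total steps: 10. Longest linear sequence: 7 steps (1, 2, 3, 7, 8, 9, 10, or equally 4, 5, 6, 7, 8, 9, 10).

Steps most likely to fail:

1. Step 7. Three processes threaten it.
- The aryl anion may be protonated before the acyl shift, which stops at O-arylation.
- The propiolate may lose CO2 at the reaction temperature.
- The phenoxide of the product may add to a second aryne or close onto its alkyne in the fluoride medium without control between the 5-exo and 6-endo modes.

Fallback, setting out from 4 and 11 and returning at 16: ortho-formylation of 4 at its only free ring position (MgCl2, Et3N, paraformaldehyde, MeCN, reflux; Casnati–Skattebøl conditions) should give 2-hydroxy-3,4,5,6-tetramethoxybenzaldehyde F1. Acetylide 12 is made from 11 with n-BuLi as in step 6 but without CO2. Adding F1 to 2.2 equivalents of 12 in THF at −78 °C (one equivalent serves as base for the phenol) should give the racemic propargylic alcohol 3-[2-(benzyloxy)-6-methoxyphenyl]-1-(2-hydroxy-3,4,5,6-tetramethoxyphenyl)prop-2-yn-1-ol F2. Oxidation of the activated alcohol with MnO2 in CH2Cl2 at rt then delivers ynone 16.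

2. Step 10. The double demethylation may stall after the first cleavage, may remove a third methyl group (O7 or O6'), or the acidic work-up may open and reclose the pyranone and so scramble the oxygen pattern.

Fallback, setting out from 18 and returning at 21; it replaces the second Lewis-acid cleavage by an oxidative one whose site is fixed by the free 5-hydroxyl.
- MgI2·OEt2 in toluene–Et2O at 60 °C removes only the carbonyl-chelated 5-methyl group and should spare the benzyl ether, giving 2-[2-(benzyloxy)-6-methoxyphenyl]-5-hydroxy-6,7,8-trimethoxy-4H-chromen-4-one F3.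
- IBX in DMF at rt delivers oxygen to the only non-fused carbon ortho to that phenol, C6, and expels its methoxy group, giving 2-[2-(benzyloxy)-6-methoxyphenyl]-7,8-dimethoxy-4H-chromene-4,5,6-trione F4.
- F4 is reduced in the same flask with aqueous Na2S2O4 to 2-[2-(benzyloxy)-6-methoxyphenyl]-5,6-dihydroxy-7,8-dimethoxy-4H-chromen-4-one F5.
- Hydrogenolysis as in step 9 (H2, Pd/C) then gives 21.

3. Step 2. N-bromosuccinimide may oxidise the very electron-rich para-methoxyphenol to a quinone in place of substituting the ring.

Fallback, setting out from 1 and returning at 5; the order of halogenation and hydroxylation is reversed so that no free phenol meets the brominating agent.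
- NBS in MeCN at rt brominates the ether 1 to 1-bromo-2,3,4,5-tetramethoxybenzene F6.
- Lithium 2,2,6,6-tetramethylpiperidide (LiTMP) in THF at −78 °C, with B(OiPr)3 present from the start, metalates the C–H flanked by bromine and methoxy and traps it at once as dipropan-2-yl (2-bromo-3,4,5,6-tetramethoxyphenyl)boronate F7.
- F7 is oxidised in the same flask with AcOH and 30% H2O2 to bromophenol 5.

**Further compounds**

F1 | step 7 | 2-hydroxy-3,4,5,6-tetramethoxybenzaldehyde | COc1c(O)c(C=O)c(OC)c(OC)c1OC
F2 | step 7 | 3-[2-(benzyloxy)-6-methoxyphenyl]-1-(2-hydroxy-3,4,5,6-tetramethoxyphenyl)prop-2-yn-1-ol (racemic) | COc1cccc(OCc2ccccc2)c1C#CC(O)c1c(O)c(OC)c(OC)c(OC)c1OC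
F3 | step 10 | 2-[2-(benzyloxy)-6-methoxyphenyl]-5-hydroxy-6,7,8-trimethoxy-4H-chromen-4-one | COc1cccc(OCc2ccccc2)c1-c1cc(=O)c2c(O)c(OC)c(OC)c(OC)c2o1
F4 | step 10 | 2-[2-(benzyloxy)-6-methoxyphenyl]-7,8-dimethoxy-4H-chromene-4,5,6-trione | COC1=C(OC)C(=O)C(=O)C2=C1OC(=CC2=O)c1c(OC)cccc1OCc1ccccc1
F5 | step 10 | 2-[2-(benzyloxy)-6-methoxyphenyl]-5,6-dihydroxy-7,8-dimethoxy-4H-chromen-4-one | COc1cccc(OCc2ccccc2)c1-c1cc(=O)c2c(O)c(O)c(OC)c(OC)c2o1
F6 | step 2 | 1-bromo-2,3,4,5-tetramethoxybenzene | COc1cc(Br)c(OC)c(OC)c1OC
F7 | step 2 | dipropan-2-yl (2-bromo-3,4,5,6-tetramethoxyphenyl)boronate | COc1c(OC)c(OC)c(Br)c(B(OC(C)C)OC(C)C)c1OC
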